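**Assumptions**
- The target has no stereocentres, so "single enantiomer" does not apply. Its stereo-elements are the Z-disubstituted alkene in the side chain and the E-enone, and both are set below.
- 5-Methoxyresorcinol, 4-hydroxybenzaldehyde, trimethyl phosphonoacetate and the Weinreb phosphonoacetamide are commercial.
- n-BuLi lithiates 2 between its two OMOM groups in preference to the OMe/OMOM-flanked positions.

## Retrosynthetic overview
1. The target comes from mild, non-acidic removal of three MOM groups from chalcone 12. The Z-allylic tertiary alcohol next to phenols is acid-labile, so it must be deprotected late and gently.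
2. Chalcone 12 comes from ortho-lithiation of Z-styryl carbinol 7 and addition to the E-Weinreb cinnamamide 11. This builds the E-enone without an aldol on free phenols.
3. Carbinol 7 comes from a proposed new triplet-sensitised E→Z isomerisation of E-carbinol 6. Carbinol 6 comes from MeMgBr on E-cinnamate 5, which comes from HWE on aldehyde 3.
4. Aldehyde 3 comes from directed ortho-metalation of 2 between the two OMOM groups, which fixes the 3'-regiochemistry by symmetry. Both remaining C–H sites are then equivalent for acylation.
5. No ring is formed. Both arenes come from commercial phenols, and the enone C=C is formed in step 8.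

## Route

**Step 1**
Reactants: 1 (5-methoxyresorcinol)
Product: 2 (1-methoxy-3,5-bis(methoxymethoxy)benzene)
Conditions: NaH (2.4 equiv), MOMCl (2.4 equiv), THF/DMF, 0 °C → rt
Reagents that add atoms: MOMCl, ClCOC
Why: Williamson-type O-alkylation of the two phenoxides gives bis-MOM ethers, which are the strong directing groups needed in step 2.

**Step 2**
Reactants: 2
Product: 3 (2,6-bis(methoxymethoxy)-4-methoxybenzaldehyde)
Conditions: n-BuLi (1.2 equiv), THF, −20 → 0 °C, 2 h; then DMF (3 equiv), −78 °C → rt
Reagents that add atoms: DMF, CN(C)C=O (supplies the CHO)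
Why: Directed ortho-metalation is cooperatively directed by both OMOM groups to C4, the carbon between them, and quenching with DMF (Bouveault formylation) gives the aldehyde at the carbon that will carry the side chain.

**Step 3**
Reactants: 3; 4 (trimethyl phosphonoacetate)
Product: 5 (methyl (E)-3-[2,6-bis(MOMO)-4-methoxyphenyl]acrylate)
Conditions: 4 + NaH, THF, 0 °C; add 3; 0 → 60 °C
Reagents that add atoms: none (4 is a reactant)
Why: Horner–Wadsworth–Emmons olefination gives the E-enoate; heating is needed because the aldehyde is di-ortho-substituted and electron-rich.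

**Step 4**
Reactants: 5
Product: 6 ((E)-4-[2,6-bis(MOMO)-4-methoxyphenyl]-2-methylbut-3-en-2-ol)
Conditions: MeMgBr (4 equiv), THF, 0 °C → rt; NH4Cl(aq) quench
Reagents that add atoms: MeMgBr, C[Mg]Br
Why: Double Grignard addition to the ester, via the methyl ketone, gives the tertiary carbinol; conjugate addition is disfavoured by the hindered β-aryl carbon, and MOM ethers and the E-alkene survive.

**Step 5**
Reactants: 6
Product: 7 ((Z)-4-[2,6-bis(MOMO)-4-methoxyphenyl]-2-methylbut-3-en-2-ol)
Conditions: [Ir{dF(CF3)ppy}2(dtbbpy)]PF6 (1 mol%), MeCN (0.05 M), degassed, blue LEDs (450 nm), 25 °C, 24 h; then AgNO3-SiO2 chromatography to remove residual E (recycle)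
Reagents that add atoms: none
Why: Proposed new method: contra-thermodynamic triplet-energy-transfer E→Z isomerisation of a hindered, electron-rich, tertiary-carbinol β-alkylstyrene. The planar-ish E isomer is sensitised by the Ir triplet donor and twists through the perpendicular triplet. The Z isomer has the 2,6-dialkoxyaryl ring forced perpendicular to the alkene by the cis CMe2OH group, so its triplet energy is too high to be sensitised and it accumulates at the photostationary state, which sets the Z geometry. The closest known reaction type is Gilmour/Weaver-type photocatalytic E→Z isomerisation of cinnamates and β-alkylstyrenes; it has not been shown on this substrate class.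

**Step 6**
Reactants: 8 (4-hydroxybenzaldehyde)
Product: 9 (4-(methoxymethoxy)benzaldehyde)
Conditions: MOMCl (1.2 equiv), iPr2NEt (1.5 equiv), CH2Cl2, 0 °C → rt
Reagents that add atoms: MOMCl, ClCOC
Why: Standard phenol MOM protection, so the B-ring phenol survives the organolithium step.

**Step 7**
Reactants: 9; 10 (diethyl [2-(methoxy(methyl)amino)-2-oxoethyl]phosphonate)
Product: 11 ((E)-N-methoxy-N-methyl-3-[4-(MOMO)phenyl]acrylamide)
Conditions: 10 + NaH, THF, 0 °C; add 9; 0 °C → rt
Reagents that add atoms: none (10 is a reactant)
Why: HWE olefination of the Weinreb phosphonoacetamide gives the E-Weinreb cinnamamide.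

**Step 8**
Reactants: 7; 11
Product: 12 (tris-MOM chalcone)
Conditions: 7, n-BuLi (2.6 equiv), TMEDA (2.6 equiv), THF, 0 °C, 2 h; then 11 (1.3 equiv), −78 → 0 °C; NH4Cl(aq)
Reagents that add atoms: none (11 is a reactant)
Why: The first equivalent of base forms the alkoxide and the second lithiates by directed ortho-metalation between OMe and OMOM; the two such sites are equivalent by symmetry, so only one regioisomer results. Weinreb-amide 1,2-addition then gives the E-chalcone via a stable chelated tetrahedral intermediate, with the Z-alkene untouched.

**Step 9**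
Reactants: 12
Product: 13 (target)
Conditions: TMSOTf (8 equiv), 2,2'-bipyridyl (12 equiv), CH2Cl2, 0 °C → rt, 6 h; then H2O; then K2CO3 (cat.), MeOH, 0 °C, 10 min; NaH2PO4 workup
Reagents that add atoms: none
Why: The aromatic-MOM-selective TMSOTf/bipyridyl cleavage (Fujioka-type) proceeds under buffered, non-protic-acid conditions, so the Z-allylic tertiary alcohol does not ionise to the chromene; the brief K2CO3/MeOH step removes any TMS ether on the tertiary OH.

## Compound list
1 | 5-methoxyresorcinol | COc1cc(O)cc(O)c1 | starting material
2 | 1-methoxy-3,5-bis(methoxymethoxy)benzene | COc1cc(OCOC)cc(OCOC)c1 | intermediate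
3 | 2,6-bis(MOMO)-4-methoxybenzaldehyde | COc1cc(OCOC)c(C=O)c(OCOC)c1 | intermediate
4 | trimethyl phosphonoacetate | COC(=O)CP(=O)(OC)OC | starting material
5 | methyl (E)-3-[2,6-bis(MOMO)-4-methoxyphenyl]acrylate | COC(=O)/C=C/c1c(OCOC)cc(OC)cc1OCOC | intermediate
6 | (E)-4-[2,6-bis(MOMO)-4-methoxyphenyl]-2-methylbut-3-en-2-ol | CC(C)(O)/C=C/c1c(OCOC)cc(OC)cc1OCOC | intermediate
7 | (Z)-4-[2,6-bis(MOMO)-4-methoxyphenyl]-2-methylbut-3-en-2-ol | CC(C)(O)/C=C\c1c(OCOC)cc(OC)cc1OCOC | intermediate
8 | 4-hydroxybenzaldehyde | O=Cc1ccc(O)cc1 | starting material
9 | 4-(methoxymethoxy)benzaldehyde | O=Cc1ccc(OCOC)cc1 | intermediate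
10 | diethyl [2-(methoxy(methyl)amino)-2-oxoethyl]phosphonate | CCOP(=O)(OCC)CC(=O)N(C)OC | starting material
11 | (E)-N-methoxy-N-methyl-3-[4-(MOMO)phenyl]acrylamide | CON(C)C(=O)/C=C/c1ccc(OCOC)cc1 | intermediate
12 | tris-MOM chalcone (2',4'-bis-OMOM, 6'-OMe, 3'-(Z)-3-hydroxy-3-methylbut-1-enyl, 4-OMOM) | COc1cc(OCOC)c(/C=C\C(C)(C)O)c(OCOC)c1C(=O)/C=C/c1ccc(OCOC)cc1 | intermediate
13 | target | COc1cc(O)c(/C=C\C(C)(C)O)c(O)c1C(=O)/C=C/c1ccc(O)cc1 | target

## Totals
- Total steps: 9.
- Longest linear sequence: 7 (steps 1, 2, 3, 4, 5, 8, 9).

## Three steps most likely to fail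
1. **Step 5 (proposed new E→Z isomerisation).** The photostationary ratio may be poor because the 2,6-dialkoxyaryl ring is already twisted in the E isomer, and the Z-allylic benzylic alcohol may degrade on prolonged irradiation. Fallback: drop steps 3–5 and run a Still–Gennari olefination of aldehyde 3 with (CF3CH2O)2P(O)CH2CO2Me, KHMDS and 18-crown-6 in THF at −78 °C. This gives the Z-cinnamate directly, and MeMgBr (as in step 4) then gives 7.
2. **Step 8 (dianion lithiation and Weinreb addition).** The free alkoxide may hinder lithiation, and the hindered aryllithium may give conjugate addition or low conversion. Fallback: protect the tertiary OH as its TES ether, lithiate with 1.2 equiv n-BuLi and acetylate with N-acetylmorpholine, then run KOH/EtOH Claisen–Schmidt condensation with 9 and finish as in step 9.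
3. **Step 9 (global MOM removal).** The Z-allylic tertiary alcohol may ionise to the 2,2-dimethylchromene, or the 2'-hydroxychalcone may cyclise to a flavanone. Fallback: rebuild the route with SEM ethers in place of MOM (SEMCl in steps 1 and 6) and remove them at the end with TBAF or MgBr2, which avoids Lewis and Brønsted acid entirely.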